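## The problem

The target **39** is a lobane-type diterpenoid built on a cyclohexane ring (C1–C6). C1 is quaternary and carries a methyl group (C7) and a vinyl group (C8=C9); C2 carries an isopropenyl group (C10(=C11)–C12); C4 carries the side chain C13(=C14H–C15H2–C16H(OH)–C17Me2OH)–C18H2OAc.

Four stereocentres must be set. In the ring these are C1 (R), C2 (R) and C4 (S), with the C1 methyl, the C2 isopropenyl and the C4 side chain on one face and the vinyl group trans to the isopropenyl group. In the chain it is C16 (S). The C13=C14 alkene must have C18 cis to C15 (Z).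

The vicinal pair C1/C2, one member quaternary, is the hard part. C4 lies 1,3 to C2 and can dictate both centres if the ring is formed through a chair transition state with the C4 substituent equatorial. C16 is five bonds from the ring, cannot be controlled by it and is best taken from the chiral pool. The trisubstituted alkene needs a stereoselective olefination.

Fragile groups are the primary allylic acetate (lost to base, hydride and zerovalent palladium), the secondary/tertiary diol (to be masked as an acetonide) and the 1,5-diene, which cyclises under acid, as does any cyclodecadiene precursor.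

The feature that opens the structure is that C9=C8–C1–C2–C10=C11 is a 1,5-diene. Breaking C1–C2 and joining C9 to C11 in the retro-Cope sense turns the ring and its three stereocentres into an (E,E)-cyclodeca-1,5-diene with a single stereocentre, C4.

## Retrosynthesis

**Protecting-group end game (39 ⇐ 38 ⇐ 37 ⇐ 36).** No skeletal bond is cut. The acetonide of **38** is hydrolysed last; the acetate of **38** comes from alcohol **37**, and this from the PMB ether **36**. The acetate cannot be present earlier: the ring-forming base and the hydride used for desulfonylation would destroy it, and zerovalent palladium would ionise it. An ether at C18 is therefore carried through. Its exchange for acetate is placed after the rearrangement, on the robust elemane, and not on the acid-sensitive cyclodecadiene. The forward steps ask only for an oxidative debenzylation that spares isolated alkenes, an acylation and a mild ketal hydrolysis.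

**Cope disconnection (36 ⇐ 35).** The C1–C2 bond is cut and C9 is joined to C11. Alkylative closures at C3–C4 or C4–C5, or a cycloaddition across C1–C6/C2–C3, would each leave the quaternary centre or its neighbour to be made separately. This cut removes both at once and leaves the side chain untouched. The precursor **35** has one stereocentre instead of three and no quaternary carbon. The forward reaction must pass through the chair–chair conformer of the ten-membered ring with the C4 substituent pseudo-equatorial, both ring alkenes must be E, and acid must be excluded.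

**Ring closure (35 ⇐ 34 ⇐ 32).** The C9–C11 bond is cut. It is the only ring bond flanked by two allylic carbons, so both partners are activated: an allylic sulfone carbanion at C9 and an allylic bromide at C11. Cutting at C3–C4 or C4–C5 would instead make the stereocentre in the ring-forming step. The C9–C11 bond is also the one the Cope step breaks again, so the activating group leaves no trace in the ring. The sulfone is put on C9 and not on C11: in the hydride removal (**34** → **35**) the allyl termini are then C9 and the fully substituted C1, a clear choice, whereas a C11 sulfone would offer two secondary termini. The open-chain **32** is simpler by one medium ring. The forward closure needs high dilution.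

**Functional-group set-up (32 ⇐ 31 ⇐ 30 ⇐ 28 ⇐ 27).** No C–C bond is cut. Three oxygen termini are told apart by their protecting groups. The C9 silyl ether (TBS) is removed first and turned into the sulfone (**27** → **28** → **30**). The C11 silyl ether (TBDPS) is removed next and turned into the bromide only immediately before cyclisation (**30** → **31** → **32**). The C18 PMB ether stays. The order is dictated by the lability of the allylic bromide and by the acidity of the sulfone, which could not have survived the earlier organolithium and ylide steps.

**Side-chain alkene (27 ⇐ 25 + 5).** The C13=C14 bond is cut. A Wittig reaction between the α-alkoxy ketone **25** and the ylide of phosphonium salt **5** is preferred over an olefination with the carbonyl on the C14 side. Ketones carrying an α-alkoxymethyl group are the one ketone class that gives trisubstituted alkenes with useful control, and the sense (alkoxymethyl carbon cis to the ylide carbon) is the one needed. The alkene is installed before the ring is closed so that no enolisable ketone is present when the sulfone carbanion is generated. Salt **5** brings C14–C17 with C16 already set.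

**Ketone (25 ⇐ 23 + 7, 23 ⇐ 22).** The C13–C18 bond is cut: the Weinreb amide **23** takes up the alkoxymethyllithium made from stannane **7**. This brings in C18 with its oxygen in one step and keeps C4 configurationally safe. **23** comes from the imide **22** by transamination.

**Stereocentre C4 (22 ⇐ 20 + 11, 20 ⇐ 17 + 18).** The C3–C4 bond is cut. An Evans alkylation of imide **20** with the allylic iodide **11** is chosen because enolates of this type alkylate cleanly only with activated halides; the allylic arm is therefore the electrophile and the saturated arm sits in the acyl group. The acid **17** must have three methylene groups between the carboxyl carbon and the trisubstituted alkene, since a shorter homologue would close a nine-membered ring. The electrophile must carry its two allylic termini in differentiated form (iodide at C3, silyl ether at C11). The (R)-auxiliary **18** gives the S configuration at C4.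

**Building blocks (17 ⇐ 15 ⇐ 14 ⇐ 12; 11 ⇐ 10 ⇐ 9 ⇐ 8; 5 ⇐ 4 ⇐ 3 ⇐ 2 ⇐ 1; 7 ⇐ 6).**
- The E geometry of C1=C8 is fixed by a syn carboalumination of alkyne **12**, followed by hydroxymethylation, silylation and carboxylation of the chloride.
- The E geometry of C2=C10 is fixed by an SN2′ opening of vinyl epoxide **8**.
- The C16 stereocentre comes from the L-malic-acid-derived lactone **1** through triol **2**, acetonide **3** and iodide **4**.
- Stannane **7** is made from **6** by etherification.

Both ring alkenes are thus geometrically pure before they meet, which the stereospecific Cope step requires.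

## Roads not taken

**Alternative 1:** The cut is the C15–C16 bond of the side chain. In the forward key step the silyl ketene acetal of the 6-vinyl-1,4-dioxan-2-one A1 (LDA, Me3SiCl), which carries the finished elemane ring at C6, undergoes an Ireland–Claisen ring contraction to the dihydropyran acid A2.
- Merits: C18 and C15 become ring atoms of the dihydropyran, so the C13=C14 geometry is enforced and not merely selected. C16 is set by chirality transfer.
- Weak points: the route presupposes the elemane ring with all three stereocentres and does nothing for them. A1 needs a fully substituted carbinol of defined configuration next to C4. The lactone enolate can only react through a boat transition state. Afterwards the cyclic allylic ether of A2 must be cleaved between oxygen and C18 without touching the 1,5-diene, and the acid must be turned into the tertiary carbinol.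
- Comparison: for the alkene geometry this road is better than the Wittig step of the chosen plan. Against that, the chosen plan needs no ether cleavage, takes C16 from the chiral pool, has a fallback for the olefination, and solves the ring problem that Alternative 1 leaves open.

**Alternative 2:** The cuts are the C1–C6 and C2–C3 ring bonds. In the forward key step the diene A3 adds to the dienophile A4 under a chiral cationic boron Lewis acid and gives the cycloadduct A5, with the quaternary C1 and C2 set and formyl trans to ester.
- Merits: the two hardest stereocentres are made in one catalytic step from achiral materials, the regiochemistry follows the usual preference of 2-silyloxydienes, and no medium ring is needed.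
- Weak points: vinyl and isopropenyl still have to be made from the formyl and ester groups (olefination; double methyl addition and a dehydration that must go to the less substituted alkene). The C4 stereocentre and the whole side chain, including the Z alkene, must be attached afterwards to the ketone latent in the silyl enol ether of A5.
- Comparison: this road reaches the ring core in fewer steps and is the better one in step economy up to that point. Against that, in the chosen plan the vinyl and isopropenyl groups and both ring stereocentres appear in their final form in a single reagent-free step, and the side chain is complete before the ring exists, so no late C4 functionalisation is required.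

**Alternative 3:** The cut is the C4–C5 ring bond. In the forward key step a zerovalent palladium catalyst (Pd2(dba)3, 1,2-bis(diphenylphosphino)ethane) ionises the secondary allylic carbonate of the open-chain bis-sulfone A6, and the bis(phenylsulfonyl)methyl carbanion closes onto the allyl terminus to give the cyclohexane A7 with the trisubstituted alkene.
- Merits: a six-membered ring closure is kinetically far easier than a ten-membered one, the conditions are neutral, and ring and alkene are formed together.
- Weak points: A6 must already contain the acyclic quaternary/tertiary pair C1/C2, so the hardest problem is moved and not solved. The C4 configuration rests on 1,3-induction in the cyclisation. The alkene geometry rests on the syn/anti preference of the allyl complex. Two sulfonyl groups at C5 have to be removed afterwards.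
- Comparison: the ring closure of this road is more reliable than the macrocyclisation of the chosen plan, and both need a reductive desulfonylation. Against that, the chosen plan uses one stereocentre, made by a dependable auxiliary alkylation, to control C1 and C2 through a stereospecific rearrangement.

Key step: step 23

## Route

Remark on the chemistry: lactone **1** is taken as the commercial (S)-enantiomer derived from L-malic acid. The cyclic sulfone **34** is carried as a mixture of epimers at C9, which is of no consequence because that centre becomes a methylene group in step 22. Atom labels C1–C18 are those defined for the target in the first section.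

Step 1
Reactants: 1 (S)-3-hydroxydihydrofuran-2(3H)-one
Product: 2 (S)-4-methylpentane-1,3,4-triol
Conditions: MeMgBr (3.5 equiv), THF, 0 °C to rt; aq. NH4Cl
Reagents that add atoms: methylmagnesium bromide, C[Mg]Br
Why: Grignard addition: one equivalent deprotonates the hydroxyl and two add to the lactone carbonyl, which gives the tertiary carbinol C17 and releases the primary alkoxide; C16 is the untouched stereocentre of the chiral pool.

Step 2
Reactants: 2 (S)-4-methylpentane-1,3,4-triol
Product: 3 2-[(4S)-2,2,5,5-tetramethyl-1,3-dioxolan-4-yl]ethan-1-ol
Conditions: 2,2-dimethoxypropane, TsOH·H2O (cat.), acetone, rt; Et3N quench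
Reagents that add atoms: 2,2-dimethoxypropane, COC(C)(C)OC
Why: Acetonide formation under thermodynamic control should favour the five-membered dioxolane across the vicinal C16/C17 diol over the six-membered 1,3-dioxane, which would carry an axial methyl group; the primary hydroxyl stays free.

Step 3
Reactants: 3 2-[(4S)-2,2,5,5-tetramethyl-1,3-dioxolan-4-yl]ethan-1-ol
Product: 4 (4S)-4-(2-iodoethyl)-2,2,5,5-tetramethyl-1,3-dioxolane
Conditions: I2, PPh3, imidazole, CH2Cl2, 0 °C to rt
Reagents that add atoms: iodine, II
Why: Appel-type iodination of a primary alcohol; imidazole keeps the medium buffered so that the acetonide is not touched.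

Step 4
Reactants: 4 (4S)-4-(2-iodoethyl)-2,2,5,5-tetramethyl-1,3-dioxolane
Product: 5 triphenyl{2-[(4S)-2,2,5,5-tetramethyl-1,3-dioxolan-4-yl]ethyl}phosphonium iodide
Conditions: PPh3, NaHCO3 (solid), MeCN, 80 °C
Reagents that add atoms: triphenylphosphine, c1ccc(cc1)P(c1ccccc1)c1ccccc1
Why: SN2 quaternisation of triphenylphosphine by an unhindered primary iodide; the oxygen substituent is γ to phosphorus, so the derived ylide cannot undergo β-elimination.

Step 5
Reactants: 6 tributyl(iodomethyl)stannane
Product: 7 tributyl{[(4-methoxybenzyl)oxy]methyl}stannane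
Conditions: 4-methoxybenzyl alcohol, NaH, THF/DMF, 0 °C to rt
Reagents that add atoms: 4-methoxybenzyl alcohol, COc1ccc(CO)cc1
Why: Williamson etherification of the alkoxide with the reactive α-stannyl iodide gives the usual precursor of a protected hydroxymethyl anion.

Step 6
Reactants: 8 2-methyl-2-vinyloxirane
Product: 9 (E)-4-chloro-2-methylbut-2-en-1-ol
Conditions: TiCl4, CH2Cl2, −85 °C; aq. NaHCO3
Reagents that add atoms: titanium tetrachloride, Cl[Ti](Cl)(Cl)Cl
Why: Lewis-acid-promoted SN2′ opening of a vinyl epoxide: chloride is delivered to the vinyl terminus and the allylic alkoxide is formed with E geometry, which fixes the later C2=C10 ring alkene.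

Step 7
Reactants: 9 (E)-4-chloro-2-methylbut-2-en-1-ol
Product: 10 tert-butyl{[(E)-4-chloro-2-methylbut-2-en-1-yl]oxy}diphenylsilane
Conditions: t-BuPh2SiCl, imidazole, CH2Cl2, 0 °C to rt
Reagents that add atoms: tert-butyl(chloro)diphenylsilane, CC(C)(C)[Si](Cl)(c1ccccc1)c1ccccc1
Why: Standard silylation of a primary alcohol; the robust silyl ether marks C11 as the terminus to be unmasked last.

Step 8
Reactants: 10 tert-butyl{[(E)-4-chloro-2-methylbut-2-en-1-yl]oxy}diphenylsilane
Product: 11 tert-butyl{[(E)-4-iodo-2-methylbut-2-en-1-yl]oxy}diphenylsilane
Conditions: NaI, acetone, rt, dark; used at once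
Reagents that add atoms: sodium iodide, [Na+].[I-]
Why: Finkelstein exchange driven by precipitation of NaCl gives the allylic iodide that an enolate alkylation at low temperature requires; the alkene geometry is not affected.

Step 9
Reactants: 12 5-chloropent-1-yne
Product: 14 (E)-6-chloro-3-methylhex-2-en-1-ol, via alkenylalane 13 (not isolated)
Conditions: AlMe3 (3 equiv), Cp2ZrCl2 (0.25 equiv), CH2Cl2, 0 °C to rt; then n-BuLi, THF, −78 °C; (CH2O)n, −78 °C to rt; aq. work-up
Reagents that add atoms: trimethylaluminium, C[Al](C)C; paraformaldehyde (as formaldehyde), C=O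
Why: Negishi carboalumination adds methyl and aluminium syn across the terminal alkyne with methyl on the internal carbon, and the derived alanate is hydroxymethylated with retention; this fixes the E geometry of the later C1=C8 alkene while the primary chloride is inert.

Step 10
Reactants: 14 (E)-6-chloro-3-methylhex-2-en-1-ol
Product: 15 tert-butyl{[(E)-6-chloro-3-methylhex-2-en-1-yl]oxy}dimethylsilane
Conditions: t-BuMe2SiCl, imidazole, DMF, rt
Reagents that add atoms: tert-butyl(chloro)dimethylsilane, CC(C)(C)[Si](C)(C)Cl
Why: Standard silylation; the more labile of the two silyl groups is put on C9, the terminus to be unmasked first.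

Step 11
Reactants: 15 tert-butyl{[(E)-6-chloro-3-methylhex-2-en-1-yl]oxy}dimethylsilane
Product: 17 (E)-7-[(tert-butyldimethylsilyl)oxy]-5-methylhept-5-enoic acid, via Grignard reagent 16 (not isolated)
Conditions: Mg turnings (activated by 1,2-dibromoethane), THF, reflux; CO2, −40 °C to rt; citric acid to pH 4
Reagents that add atoms: carbon dioxide, O=C=O
Why: Grignard formation from the primary chloride and carboxylation add the carbon that becomes C13; the allylic silyl ether is stable to magnesium and to the mildly acidic work-up.

Step 12
Reactants: 17 (E)-7-[(tert-butyldimethylsilyl)oxy]-5-methylhept-5-enoic acid; 18 (R)-4-benzyloxazolidin-2-one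
Product: 20 (R)-4-benzyl-3-{(E)-7-[(tert-butyldimethylsilyl)oxy]-5-methylhept-5-enoyl}oxazolidin-2-one, via mixed pivalic anhydride 19 (not isolated)
Conditions: t-BuCOCl, Et3N, THF, −20 °C; then 18, LiCl, rt
Reagents that add atoms: none
Why: N-Acylation of the oxazolidinone through the mixed anhydride with LiCl activation is a mild procedure that leaves the silyl ether intact.

Step 13
Reactants: 20 (R)-4-benzyl-3-{(E)-7-[(tert-butyldimethylsilyl)oxy]-5-methylhept-5-enoyl}oxazolidin-2-one; 11 tert-butyl{[(E)-4-iodo-2-methylbut-2-en-1-yl]oxy}diphenylsilane
Product: 22 (R)-4-benzyl-3-[(2S,4E)-6-[(tert-butyldiphenylsilyl)oxy]-2-{(3E)-5-[(tert-butyldimethylsilyl)oxy]-3-methylpent-3-en-1-yl}-5-methylhex-4-enoyl]oxazolidin-2-one, via sodium enolate 21 (not isolated)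
Conditions: NaN(SiMe3)2 (1.1 equiv), THF, −78 °C; then 11 (1.5 equiv), −78 to −45 °C
Reagents that add atoms: none
Why: Evans alkylation: the chelated Z sodium enolate is attacked by the allylic iodide on the face opposite the benzyl group of the (R)-auxiliary, which forms the C3–C4 bond and should set C4 as S with high diastereoselectivity; direct SN2 substitution leaves the E alkene of 11 unchanged.

Step 14
Reactants: 22 (R)-4-benzyl-3-[(2S,4E)-6-[(tert-butyldiphenylsilyl)oxy]-2-{(3E)-5-[(tert-butyldimethylsilyl)oxy]-3-methylpent-3-en-1-yl}-5-methylhex-4-enoyl]oxazolidin-2-one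
Product: 23 (2S,4E)-6-[(tert-butyldiphenylsilyl)oxy]-2-{(3E)-5-[(tert-butyldimethylsilyl)oxy]-3-methylpent-3-en-1-yl}-N-methoxy-N,5-dimethylhex-4-enamide
Conditions: MeNH(OMe)·HCl, AlMe3, CH2Cl2, −15 °C to rt
Reagents that add atoms: N,O-dimethylhydroxylamine hydrochloride, CNOC.Cl
Why: Transamination of the imide by the aluminium amide gives the Weinreb amide without enolising C4; the auxiliary is released and can be recovered.

Step 15
Reactants: 23 (2S,4E)-6-[(tert-butyldiphenylsilyl)oxy]-2-{(3E)-5-[(tert-butyldimethylsilyl)oxy]-3-methylpent-3-en-1-yl}-N-methoxy-N,5-dimethylhex-4-enamide; 7 tributyl{[(4-methoxybenzyl)oxy]methyl}stannane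
Product: 25 (3S,5E)-7-[(tert-butyldiphenylsilyl)oxy]-3-{(3E)-5-[(tert-butyldimethylsilyl)oxy]-3-methylpent-3-en-1-yl}-1-[(4-methoxybenzyl)oxy]-6-methylhept-5-en-2-one, via alkoxymethyllithium 24 (not isolated)
Conditions: 7, n-BuLi, THF, −78 °C, 10 min; then 23, −78 °C; aq. NH4Cl at −78 °C
Reagents that add atoms: none
Why: Tin–lithium exchange generates the alkoxymethyllithium, which adds once to the Weinreb amide because the chelated tetrahedral intermediate survives until the quench; the low temperature suppresses rearrangement of the reagent and epimerisation at C4.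

Step 16
Reactants: 25 (3S,5E)-7-[(tert-butyldiphenylsilyl)oxy]-3-{(3E)-5-[(tert-butyldimethylsilyl)oxy]-3-methylpent-3-en-1-yl}-1-[(4-methoxybenzyl)oxy]-6-methylhept-5-en-2-one; 5 triphenyl{2-[(4S)-2,2,5,5-tetramethyl-1,3-dioxolan-4-yl]ethyl}phosphonium iodide
Product: 27 (4S,13Z,16S)-open-chain triene with C18-OPMB/C9-OTBS/C11-OTBDPS/C16,C17-acetonide, via phosphonium ylide 26 (not isolated)
Conditions: 5 (2 equiv), KN(SiMe3)2, THF, −78 to 0 °C; then 25, −78 °C to rt
Reagents that add atoms: none
Why: Wittig olefination of an α-alkoxy ketone with an unstabilised ylide: this ketone class is known to give the trisubstituted alkene in which the alkoxymethyl carbon (C18) is cis to the ylide-derived carbon (C15), the Z geometry required here; lithium-free conditions and low temperature limit enolisation of the ketone toward C4.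

Step 17
Reactants: 27 (4S,13Z,16S)-open-chain triene with C18-OPMB/C9-OTBS/C11-OTBDPS/C16,C17-acetonide
Product: 28 C9 allylic alcohol (C11-OTBDPS/C18-OPMB/acetonide retained)
Conditions: HF·pyridine, pyridine, THF, 0 °C
Reagents that add atoms: none
Why: Buffered hydrogen fluoride removes the primary tert-butyldimethylsilyl ether much faster than the tert-butyldiphenylsilyl ether, and the acetonide and the PMB ether are stable to it.

Step 18
Reactants: 28 C9 allylic alcohol (C11-OTBDPS/C18-OPMB/acetonide retained)
Product: 30 C9 allylic phenyl sulfone (C11-OTBDPS/C18-OPMB/acetonide retained), via allylic mesylate 29 (not isolated)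
Conditions: MeSO2Cl, Et3N, THF, −20 °C; then PhSO2Na, Bu4NI (cat.), DMF, rt
Reagents that add atoms: sodium benzenesulfinate, [Na+].[O-]S(=O)c1ccccc1
Why: The allylic mesylate is displaced by the sulfinate at sulfur in an SN2 reaction, which gives the primary allylic sulfone with the E alkene retained.

Step 19
Reactants: 30 C9 allylic phenyl sulfone (C11-OTBDPS/C18-OPMB/acetonide retained)
Product: 31 C11 allylic alcohol with C9 sulfone (C18-OPMB/acetonide retained)
Conditions: Bu4NF, AcOH (buffer), THF, 0 °C to rt
Reagents that add atoms: none
Why: Fluoride cleaves the remaining silyl ether; buffering with acetic acid prevents base-induced migration of the allylic sulfone double bond.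

Step 20
Reactants: 31 C11 allylic alcohol with C9 sulfone (C18-OPMB/acetonide retained)
Product: 32 C11 allylic bromide with C9 sulfone (C18-OPMB/acetonide retained)
Conditions: CBr4, PPh3, 2,6-lutidine, CH2Cl2, 0 °C; used at once
Reagents that add atoms: carbon tetrabromide, BrC(Br)(Br)Br
Why: Appel bromination of a primary allylic alcohol under neutral conditions, which neither opens the acetonide nor deprotonates the sulfone.

Step 21
Reactants: 32 C11 allylic bromide with C9 sulfone (C18-OPMB/acetonide retained)
Product: 34 (4S)-(E,E)-cyclodeca-1,5-diene with phenylsulfonyl at C9 (both C9 epimers), via lithiated sulfone 33 (not isolated)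
Conditions: LiN(SiMe3)2 (1.5 equiv), THF, 0 °C; 32 added by syringe pump over 10 h (final 2 mM); aq. NH4Cl
Reagents that add atoms: none
Why: Intramolecular alkylation of a sulfone-stabilised allylic carbanion by an allylic bromide (Biellmann-type coupling) under high dilution closes the ten-membered ring through the C9–C11 bond; alkylation occurs α to sulfur, both E alkenes are untouched, and the new centre at C9 is of no consequence.

Step 22
Reactants: 34 (4S)-(E,E)-cyclodeca-1,5-diene with phenylsulfonyl at C9 (both C9 epimers)
Product: 35 (S)-configured (E,E)-cyclodeca-1,5-diene carrying the side chain with C18-OPMB and acetonide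
Conditions: PdCl2(dppp) (10 mol%), LiBHEt3 (3 equiv), THF, 0 °C; rapid filtration through Et3N-deactivated silica, used at once
Reagents that add atoms: none
Why: Palladium-catalysed hydride desulfonylation: zerovalent palladium ionises the allylic sulfone and hydride is transferred to the less substituted terminus C9 of the allyl complex, so the trisubstituted E C1=C8 alkene should be kept; the allylic PMB ether and the acetonide are inert to LiBHEt3.

Step 23
Reactants: 35 (S)-configured (E,E)-cyclodeca-1,5-diene carrying the side chain with C18-OPMB and acetonide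
Product: 36 (1R,2R,4S)-elemane PMB ether acetonide
Conditions: toluene (0.02 M, degassed), K2CO3 (solid), 110 °C, sealed tube
Reagents that add atoms: none
Why: The reaction is a concerted, suprafacial [3,3]-sigmatropic (Cope) shift in which the C1–C2 bond forms across the ring while the C9–C11 bond breaks, which releases the vinyl group (C8=C9) and the isopropenyl group (C10=C11). The closest known reaction type is the thermal rearrangement of germacra-1(10),4-dienes to elemanes, as in the conversion of germacrene A into β-elemene. The six-membered ring closes by transannular bonding of the methyl-bearing alkene carbon C1 to the CH alkene carbon C2 through a chair-like transition state that corresponds to the chair–chair conformer of the ten-membered ring with crossed alkenes. C4 is the only stereocentre of 35; its bulky side chain takes the pseudo-equatorial position and thereby selects one of the two mirror-image chair–chair arrangements of the diene, which should fix C1 as R and C2 as R. The E geometry of both ring alkenes, combined with the chair, places the vinyl group trans to the isopropenyl group and the C1 methyl cis to it. The step needs this conformational (facial) selectivity, secured by the size of the C4 substituent, and freedom from acid, secured by the base-buffered, degassed medium. Release of medium-ring strain should drive the equilibrium to the elemane. The PMB ether and the acetonide are spectators at this temperature.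

Step 24
Reactants: 36 (1R,2R,4S)-elemane PMB ether acetonide
Product: 37 elemane C18 allylic alcohol acetonide
Conditions: DDQ, CH2Cl2/pH 7 phosphate buffer, 0 °C
Reagents that add atoms: none
Why: Oxidative cleavage of the PMB ether by hydride abstraction at the electron-rich benzylic position; the isolated vinyl, isopropenyl and trisubstituted alkenes of the elemane should not be oxidised under buffered conditions.

Step 25
Reactants: 37 elemane C18 allylic alcohol acetonide
Product: 38 acetonide of the target (C18 acetate)
Conditions: Ac2O, pyridine, DMAP (cat.), CH2Cl2, rt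
Reagents that add atoms: acetic anhydride, CC(=O)OC(C)=O
Why: Standard acylation of the only free hydroxyl group.

Step 26
Reactants: 38 acetonide of the target (C18 acetate)
Product: 39 (2Z,5S)-5,6-dihydroxy-6-methyl-2-[(1S,3R,4R)-4-ethenyl-4-methyl-3-(prop-1-en-2-yl)cyclohexyl]hept-2-en-1-yl acetate
Conditions: AcOH/H2O (4:1), 40 °C
Reagents that add atoms: none
Why: Mild acid hydrolysis of the isopropylidene ketal; the allylic acetate and the 1,5-diene should tolerate aqueous acetic acid at this temperature and no stereocentre is affected.

## Compound list

1 | (S)-3-hydroxydihydrofuran-2(3H)-one (α-hydroxy-γ-butyrolactone from L-malic acid) | O[C@H]1CCOC1=O | starting material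
2 | (S)-4-methylpentane-1,3,4-triol | OCC[C@H](O)C(C)(C)O | intermediate
3 | 2-[(4S)-2,2,5,5-tetramethyl-1,3-dioxolan-4-yl]ethan-1-ol | OCC[C@@H]1OC(C)(C)OC1(C)C | intermediate
4 | (4S)-4-(2-iodoethyl)-2,2,5,5-tetramethyl-1,3-dioxolane | ICC[C@@H]1OC(C)(C)OC1(C)C | intermediate
5 | triphenyl{2-[(4S)-2,2,5,5-tetramethyl-1,3-dioxolan-4-yl]ethyl}phosphonium iodide | [I-].c1ccccc1[P+](c1ccccc1)(c1ccccc1)CC[C@@H]1OC(C)(C)OC1(C)C | intermediate
6 | tributyl(iodomethyl)stannane | CCCC[Sn](CCCC)(CCCC)CI | starting material
7 | tributyl{[(4-methoxybenzyl)oxy]methyl}stannane | CCCC[Sn](CCCC)(CCCC)COCc1ccc(OC)cc1 | intermediate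
8 | 2-methyl-2-vinyloxirane (racemic) | C=CC1(C)CO1 | starting material
9 | (E)-4-chloro-2-methylbut-2-en-1-ol | ClC/C=C(C)/CO | intermediate
10 | tert-butyl{[(E)-4-chloro-2-methylbut-2-en-1-yl]oxy}diphenylsilane | ClC/C=C(C)/CO[Si](c1ccccc1)(c1ccccc1)C(C)(C)C | intermediate
11 | tert-butyl{[(E)-4-iodo-2-methylbut-2-en-1-yl]oxy}diphenylsilane | IC/C=C(C)/CO[Si](c1ccccc1)(c1ccccc1)C(C)(C)C | intermediate
12 | 5-chloropent-1-yne | C#CCCCCl | starting material
13 | [(E)-5-chloro-2-methylpent-1-en-1-yl]dimethylalane (formed in situ) | C[Al](C)/C=C(\C)CCCCl | intermediate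
14 | (E)-6-chloro-3-methylhex-2-en-1-ol | ClCCC/C(C)=C/CO | intermediate
15 | tert-butyl{[(E)-6-chloro-3-methylhex-2-en-1-yl]oxy}dimethylsilane | ClCCC/C(C)=C/CO[Si](C)(C)C(C)(C)C | intermediate
16 | {(E)-6-[(tert-butyldimethylsilyl)oxy]-4-methylhex-4-en-1-yl}magnesium chloride (formed in situ) | Cl[Mg]CCC/C(C)=C/CO[Si](C)(C)C(C)(C)C | intermediate
17 | (E)-7-[(tert-butyldimethylsilyl)oxy]-5-methylhept-5-enoic acid | OC(=O)CCC/C(C)=C/CO[Si](C)(C)C(C)(C)C | intermediate
18 | (R)-4-benzyloxazolidin-2-one | O=C1OC[C@@H](Cc2ccccc2)N1 | starting material
19 | (E)-7-[(tert-butyldimethylsilyl)oxy]-5-methylhept-5-enoic pivalic anhydride (formed in situ) | CC(C)(C)C(=O)OC(=O)CCC/C(C)=C/CO[Si](C)(C)C(C)(C)C | intermediate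
20 | (R)-4-benzyl-3-{(E)-7-[(tert-butyldimethylsilyl)oxy]-5-methylhept-5-enoyl}oxazolidin-2-one | O=C1OC[C@@H](Cc2ccccc2)N1C(=O)CCC/C(C)=C/CO[Si](C)(C)C(C)(C)C | intermediate
21 | sodium (Z)-enolate of 20 (formed in situ) | [Na+].O=C1OC[C@@H](Cc2ccccc2)N1/C([O-])=C/CC/C(C)=C/CO[Si](C)(C)C(C)(C)C | intermediate
22 | (R)-4-benzyl-3-[(2S,4E)-6-[(tert-butyldiphenylsilyl)oxy]-2-{(3E)-5-[(tert-butyldimethylsilyl)oxy]-3-methylpent-3-en-1-yl}-5-methylhex-4-enoyl]oxazolidin-2-one | O=C1OC[C@@H](Cc2ccccc2)N1C(=O)[C@H](C/C=C(C)/CO[Si](c2ccccc2)(c3ccccc3)C(C)(C)C)CC/C(C)=C/CO[Si](C)(C)C(C)(C)C | intermediate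
23 | (2S,4E)-6-[(tert-butyldiphenylsilyl)oxy]-2-{(3E)-5-[(tert-butyldimethylsilyl)oxy]-3-methylpent-3-en-1-yl}-N-methoxy-N,5-dimethylhex-4-enamide | CON(C)C(=O)[C@H](C/C=C(C)/CO[Si](c1ccccc1)(c2ccccc2)C(C)(C)C)CC/C(C)=C/CO[Si](C)(C)C(C)(C)C | intermediate
24 | {[(4-methoxybenzyl)oxy]methyl}lithium (formed in situ) | [Li]COCc1ccc(OC)cc1 | intermediate
25 | (3S,5E)-7-[(tert-butyldiphenylsilyl)oxy]-3-{(3E)-5-[(tert-butyldimethylsilyl)oxy]-3-methylpent-3-en-1-yl}-1-[(4-methoxybenzyl)oxy]-6-methylhept-5-en-2-one | COc1ccc(COCC(=O)[C@H](C/C=C(C)/CO[Si](c2ccccc2)(c3ccccc3)C(C)(C)C)CC/C(C)=C/CO[Si](C)(C)C(C)(C)C)cc1 | intermediate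
26 | triphenyl{2-[(4S)-2,2,5,5-tetramethyl-1,3-dioxolan-4-yl]ethylidene}phosphorane (formed in situ) | c1ccccc1P(c1ccccc1)(c1ccccc1)=CC[C@@H]1OC(C)(C)OC1(C)C | intermediate
27 | (4S,13Z,16S)-open-chain triene: C4 bears the arm C3–C2=C10(Me)–C11H2OTBDPS (E), the arm C5–C6–C1(Me)=C8–C9H2OTBS (E) and C13(=C14H–C15H2–dioxolane)(C18H2OPMB) with C18 cis to C15 | COc1ccc(COC/C(=C\C[C@@H]2OC(C)(C)OC2(C)C)[C@H](C/C=C(C)/CO[Si](c3ccccc3)(c4ccccc4)C(C)(C)C)CC/C(C)=C/CO[Si](C)(C)C(C)(C)C)cc1 | intermediate
28 | as 27 with free hydroxyl at C9 | COc1ccc(COC/C(=C\C[C@@H]2OC(C)(C)OC2(C)C)[C@H](C/C=C(C)/CO[Si](c3ccccc3)(c4ccccc4)C(C)(C)C)CC/C(C)=C/CO)cc1 | intermediate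
29 | as 28 with methanesulfonate at C9 (formed in situ) | COc1ccc(COC/C(=C\C[C@@H]2OC(C)(C)OC2(C)C)[C@H](C/C=C(C)/CO[Si](c3ccccc3)(c4ccccc4)C(C)(C)C)CC/C(C)=C/COS(C)(=O)=O)cc1 | intermediate
30 | as 28 with phenylsulfonyl at C9 | COc1ccc(COC/C(=C\C[C@@H]2OC(C)(C)OC2(C)C)[C@H](C/C=C(C)/CO[Si](c3ccccc3)(c4ccccc4)C(C)(C)C)CC/C(C)=C/CS(=O)(=O)c5ccccc5)cc1 | intermediate
31 | C9 phenyl sulfone with free hydroxyl at C11 | COc1ccc(COC/C(=C\C[C@@H]2OC(C)(C)OC2(C)C)[C@H](C/C=C(C)/CO)CC/C(C)=C/CS(=O)(=O)c3ccccc3)cc1 | intermediate
32 | C9 phenyl sulfone with bromide at C11 | COc1ccc(COC/C(=C\C[C@@H]2OC(C)(C)OC2(C)C)[C@H](C/C=C(C)/CBr)CC/C(C)=C/CS(=O)(=O)c3ccccc3)cc1 | intermediate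
33 | C9-lithiated sulfone of 32 (formed in situ) | COc1ccc(COC/C(=C\C[C@@H]2OC(C)(C)OC2(C)C)[C@H](C/C=C(C)/CBr)CC/C(C)=C/C([Li])S(=O)(=O)c3ccccc3)cc1 | intermediate
34 | (4S)-(E,E)-cyclodeca-1,5-diene with phenylsulfonyl at C9 (both C9 epimers), side chain with C18-OPMB and acetonide | COc1ccc(COC/C(=C\C[C@@H]2OC(C)(C)OC2(C)C)[C@H]3CC/C(C)=C/C(S(=O)(=O)c4ccccc4)C/C(C)=C/C3)cc1 | intermediate
35 | (S)-configured (E,E)-cyclodeca-1,5-diene, side chain with C18-OPMB and acetonide | COc1ccc(COC/C(=C\C[C@@H]2OC(C)(C)OC2(C)C)[C@H]3CC/C(C)=C/CC/C(C)=C/C3)cc1 | intermediate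
36 | (1R,2R,4S)-elemane PMB ether acetonide | C=C[C@@]1(C)CC[C@H](/C(=C/C[C@@H]2OC(C)(C)OC2(C)C)COCc2ccc(OC)cc2)C[C@@H]1C(=C)C | intermediate
37 | elemane C18 allylic alcohol acetonide | C=C[C@@]1(C)CC[C@H](/C(=C/C[C@@H]2OC(C)(C)OC2(C)C)CO)C[C@@H]1C(=C)C | intermediate
38 | acetonide of the target (C18 acetate) | C=C[C@@]1(C)CC[C@H](/C(=C/C[C@@H]2OC(C)(C)OC2(C)C)COC(C)=O)C[C@@H]1C(=C)C | intermediate
39 | (2Z,5S)-5,6-dihydroxy-6-methyl-2-[(1S,3R,4R)-4-ethenyl-4-methyl-3-(prop-1-en-2-yl)cyclohexyl]hept-2-en-1-yl acetate | C=C[C@@]1(C)CC[C@H](/C(=C/C[C@H](O)C(C)(C)O)COC(C)=O)C[C@@H]1C(=C)C | target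

## Step count and least certain steps

Total step count: 26. Longest linear sequence: 18 steps (steps 9 to 26, from **12**).

**Step 23 (key step).** The most likely failure is a proton-initiated transannular cyclisation of the cyclodecadiene to bicyclic olefins that competes with the sigmatropic shift at 110 °C, or a rearrangement that stops short of completion. The fallback replaces the thermal pericyclic process by its metal-promoted, stepwise counterpart. Starting again from **35**, a catalytic amount of PdCl2(PhCN)2 (divalent palladium) in THF at room temperature forms the same C1–C2 bond through a cyclisation-induced rearrangement via a palladium-bound cyclohexyl cation. This is a known way of running Cope rearrangements of 1,5-dienes, cyclodeca-1,5-dienes included, far below the thermal threshold. It returns to the route at **36** and makes no new compound.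

**Step 21.** The most likely failure is intermolecular alkylation (oligomerisation) outrunning closure of the strained ten-membered ring, or base-induced elimination of HBr from the allylic bromide. The fallback closes the ring without any carbanion, by reductive allyl–allyl coupling on zerovalent nickel. It sets out from **27**: both silyl ethers are removed with Bu4NF to give the diol F1, this is converted with CBr4/PPh3 into the bis(allylic) dibromide F2, and slow addition of F2 to Ni(cod)2 in DMF joins C9 to C11. The route is rejoined at **35**, and steps 17 to 22 are bypassed.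

**Step 22.** The most likely failure is hydride delivery to C1 instead of C9 (alkene transposition), or loss of E geometry through isomerisation of the allyl-palladium intermediate inside the strained ring. The fallback rearranges first and removes sulfur afterwards. It sets out from **34**: heating in toluene at 110 °C effects the Cope rearrangement of the sulfone itself and gives the elemane alkenyl sulfone F3, in which the sulfonyl group sits on the terminal carbon C9 of the new vinyl group. This alkenyl carbon–sulfur bond is then cleaved by electron transfer (sodium amalgam, Na2HPO4, MeOH/THF, −20 °C), which involves no allyl intermediate. The route is rejoined at **36**.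

**Step 16.** The most likely failure is erosion of the Z selectivity because the ketone is α-branched, together with enolisation of the ketone by the ylide (lower conversion, possible epimerisation at C4). The fallback builds the same alkene by β-oxido ylide hydroxymethylation, which places the new hydroxymethyl carbon cis to the aldehyde-derived substituent. It sets out from **22**:
- LiBH4 reduction gives the primary alcohol F4, which is converted with I2/PPh3/imidazole into the iodide F5 and with PPh3 into the phosphonium iodide F6.
- The ylide of F6 (n-BuLi, THF, −78 °C) is added to the aldehyde F7, made from alcohol **3** by Dess–Martin oxidation.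
- The betaine is deprotonated with a second equivalent of alkyllithium and the β-oxido ylide is trapped with formaldehyde, which gives the allylic alcohol F8 with C18 cis to C15.
- Etherification with NaH and 4-methoxybenzyl chloride rejoins the route at **27**.

**Step 14.** The most likely failure is attack of the aluminium amide on the ring carbonyl of the auxiliary (endocyclic cleavage), because the acyl group is α-branched. The fallback goes through the free acid. It sets out from **22**: LiOH/H2O2 in THF/H2O at 0 °C gives the carboxylic acid F9, which is coupled with N,O-dimethylhydroxylamine hydrochloride (EDC, HOBt, i-Pr2NEt). The route is rejoined at **23**.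

## Further compounds

F0 | step 23 | none | none
F1 | step 21 | open-chain C9,C11-diol (C18-OPMB, acetonide) | COc1ccc(COC/C(=C\C[C@@H]2OC(C)(C)OC2(C)C)[C@H](C/C=C(C)/CO)CC/C(C)=C/CO)cc1
F2 | step 21 | open-chain C9,C11-dibromide (C18-OPMB, acetonide) | COc1ccc(COC/C(=C\C[C@@H]2OC(C)(C)OC2(C)C)[C@H](C/C=C(C)/CBr)CC/C(C)=C/CBr)cc1
F3 | step 22 | elemane PMB ether acetonide with (E)-2-(phenylsulfonyl)ethenyl at C1 | O=S(=O)(c1ccccc1)/C=C/[C@@]1(C)CC[C@H](/C(=C/C[C@@H]2OC(C)(C)OC2(C)C)COCc2ccc(OC)cc2)C[C@@H]1C(=C)C
F4 | step 16 | (2S,4E)-6-[(tert-butyldiphenylsilyl)oxy]-2-{(3E)-5-[(tert-butyldimethylsilyl)oxy]-3-methylpent-3-en-1-yl}-5-methylhex-4-en-1-ol | OC[C@H](C/C=C(C)/CO[Si](c1ccccc1)(c2ccccc2)C(C)(C)C)CC/C(C)=C/CO[Si](C)(C)C(C)(C)C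
F5 | step 16 | primary iodide from F4 | IC[C@H](C/C=C(C)/CO[Si](c1ccccc1)(c2ccccc2)C(C)(C)C)CC/C(C)=C/CO[Si](C)(C)C(C)(C)C
F6 | step 16 | triphenylphosphonium iodide from F5 | [I-].c1ccccc1[P+](c1ccccc1)(c1ccccc1)C[C@H](C/C=C(C)/CO[Si](c1ccccc1)(c2ccccc2)C(C)(C)C)CC/C(C)=C/CO[Si](C)(C)C(C)(C)C
F7 | step 16 | 2-[(4S)-2,2,5,5-tetramethyl-1,3-dioxolan-4-yl]acetaldehyde | O=CC[C@@H]1OC(C)(C)OC1(C)C
F8 | step 16 | (Z)-allylic alcohol corresponding to 27 with free hydroxyl at C18 | OC/C(=C\C[C@@H]1OC(C)(C)OC1(C)C)[C@H](C/C=C(C)/CO[Si](c2ccccc2)(c3ccccc3)C(C)(C)C)CC/C(C)=C/CO[Si](C)(C)C(C)(C)C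
F9 | step 14 | (2S,4E)-6-[(tert-butyldiphenylsilyl)oxy]-2-{(3E)-5-[(tert-butyldimethylsilyl)oxy]-3-methylpent-3-en-1-yl}-5-methylhex-4-enoic acid | OC(=O)[C@H](C/C=C(C)/CO[Si](c1ccccc1)(c2ccccc2)C(C)(C)C)CC/C(C)=C/CO[Si](C)(C)C(C)(C)C
A1 | alternative 1 | 6-ethenyl-1,4-dioxan-2-one carrying the elemane ring at C6 | C=C[C@@]1(C)CC[C@H]([C@]2(C=C)COCC(=O)O2)C[C@@H]1C(=C)C
A2 | alternative 1 | (S)-5-[(1S,3R,4R)-4-ethenyl-4-methyl-3-(prop-1-en-2-yl)cyclohexyl]-3,6-dihydro-2H-pyran-2-carboxylic acid | C=C[C@@]1(C)CC[C@H](C2=CC[C@H](OC2)C(=O)O)C[C@@H]1C(=C)C
A3 | alternative 2 | 2-(triisopropylsilyloxy)buta-1,3-diene | C=CC(=C)O[Si](C(C)C)(C(C)C)C(C)C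
A4 | alternative 2 | ethyl (E)-3-methyl-4-oxobut-2-enoate | CCOC(=O)/C=C(\C)C=O
A5 | alternative 2 | ethyl 2-formyl-2-methyl-5-(triisopropylsilyloxy)cyclohex-4-ene-1-carboxylate, formyl trans to ester | O=C[C@@]1(C)CC=C(O[Si](C(C)C)(C(C)C)C(C)C)C[C@@H]1C(=O)OCC
A6 | alternative 3 | open-chain bis(phenylsulfonyl)methane with secondary allylic methyl carbonate (alkene geometry and carbonate configuration left open) | C=C[C@@](C)(CC(S(=O)(=O)c1ccccc1)S(=O)(=O)c1ccccc1)[C@H](CC=C(CO[Si](C)(C)C(C)(C)C)C(OC(=O)OC)C[C@@H]1OC(C)(C)OC1(C)C)C(=C)C
A7 | alternative 3 | C5 bis(phenylsulfonyl)cyclohexane with silyl ether and acetonide | C=C[C@@]1(C)CC(S(=O)(=O)c2ccccc2)(S(=O)(=O)c2ccccc2)[C@H](/C(=C/C[C@@H]2OC(C)(C)OC2(C)C)CO[Si](C)(C)C(C)(C)C)C[C@@H]1C(=C)C
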